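If the hunch is that alpha has merely stalled and a longer wait will carry L further, the readings argue against it.

| setting | alpha | theta | flask |
|---|---|---|---|
| Z | 0.092 M | 0.062 M | 0.092 M |
| E | 0.184 M | 0.184 M | 0.184 M |
| J | 0.46 M | 0.46 M | 0.460 M |
| X | 0.10 mM | 0.10 mM | 0.10 mM |
| remark | the very flask that is asked about, followed so far | run made earlier |  |
| time |  |  | 10 h |

| alpha: time / h | alpha: L / % | theta: time / min | theta: L / % |
|---|---|---|---|
| 2.50 | 54.2 | 3.00 | 19.0 |
| 5.00 | 57.2 | 8.00 | 27.6 |
| 8.00 | 56.9 | 20.0 | 33.5 |
| 10.0 | 57.2 | 40.0 | 40.8 |

(each reading ± 0.3 percentage points)

- spring: at 10 h add X, 50.0% of the amount charged, then wait 10 h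
- noon: change nothing and wait 10 h more
- dusk: at 10 h add E, 50.0% of the amount charged, then wait 10 h
- midnight: at 10 h take out 90% of the L then present, then wait 10 h

- L that was removed still counts
- what may be going on: X -> D; Z <-> G; Z + E + X -> X + L; J + E + X -> X + Q
- additions bring no volume worth counting

1. L, in percent of the Z first charged, at 10 h
2. the remedy with the largest gain of L, or "none" below 2 percentage points (spring / noon / dusk / midnight / none)
3. L present, with what was taken out counted in, in percent of the Z first charged, after spring
4. L present, with what was taken out counted in, in percent of the Z first charged, after noon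

Alpha reads flat from 5.00 h on, at a mean of 57.1%, and that is the quick number for now and for noon. L at that mean has used 28.6% of the E charged, so the stop is taken here as loss of X, though the readings do not rule out E going to J.

Theta differs from alpha in the charge of Z. With E and X frozen, each step on the card that takes Z is pseudo-first-order in Z, so the unturned fraction, one minus L, should follow one curve in both runs. Theta at 8.00 min can therefore stand for alpha at that time. The natural logarithm of that unturned fraction over alpha's at the plateau is 0.523, the reach of one charge of X: what the charge does to the unturned fraction over its remaining working life.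

A dose scales the reach, so spring's dose of 50.0% gives L 67.0%, a gain of 9.9 percentage points, more than 2 points. On this reckoning dusk adds E without adding X, and midnight removes L, which no step on the card takes back.

The forecast gave 57.1% for now, spring as best, 66.5% after spring and 57.1% after noon, with “waiting changes nothing”. On spring the reckoning above stands 0.50 points higher.

The flask gives 57.2%, best spring with a gain of 8.9 points, 66.1% after spring and 57.2% after noon.

    X → D (k = 2.11 × 10⁻⁴ s⁻¹)
    Z ⇌ G (K = 8.30, k = 0.00469 s⁻¹)
    Z + E + X → X + L (k = 99.9 M⁻² s⁻¹)
    J + E + X → X + Q (k = 0.954 M⁻² s⁻¹)

At the charged E and X, Z and G together halve in 0.974 h, while X halves in 0.913 h. At 10.0 h the flask holds X at 0.0502% and D at 99.9% of the catalyst charged, beside Z at 4.60% and G at 38.2% of the Z charged. Spring lowered the logarithm by 0.233, against 0.262 from the reach. In the neighbouring flask with E at 0.74 M, the reach scales to 2.10, which from theta's unturned fraction gives L 91.2%; the computed neighbour gives 94.4%.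

The runs were generated by integration on assumed constants.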